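## Retrosynthetic overview

1. The last bonds formed are the two oxirane C–O bonds: a site- and face-selective 5,6-epoxidation of the (3R)-3-hydroxy-β-end "deepoxy" C40 polyene sets C5 and C6.
2. The C40 polyene is cut at C11=C12 (Wittig) into a zeaxanthin-type C15 phosphonium salt (three steps from actinol and the C6 enynol) and a C25 keto-butenolide aldehyde.
3. The C25 aldehyde is cut at C8'–C9' (Negishi sp3–sp2) into a bromoethyl-enone-derived alkylzinc and an α-bromo-γ-ylidenebutenolide trienal, the latter from 3-bromofuranone and C10-dialdehyde by vinylogous aldol condensation.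
4. The bromoethyl enone comes from a Johnson–Claisen ester by reduction, Appel bromination and allylic oxidation; C6' is set by CBS reduction followed by [3,3] chirality transfer.
5. Ring order: the cyclohexenone, furanone and cyclohexane rings are bought; the β-ring alkene appears on salt formation; the oxirane is the only ring made and is closed last.

Assumption: 2,4,4-trimethylcyclohex-2-enone, 3-bromofuran-2(5H)-one, C10-dialdehyde, (E)-3-methylpent-2-en-4-yn-1-ol and (4R,6R)-actinol (the industrial zeaxanthin intermediate) are taken as purchasable.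

## Route

Step 1
Reactants: 1 2,4,4-trimethylcyclohex-2-en-1-one
Product: 2 (1S)-2,4,4-trimethylcyclohex-2-en-1-ol
Conditions: (R)-Me-CBS (10 mol %), BH3·SMe2, THF, −20 °C; MeOH quench
Reagents that add atoms: none
Why: Corey–Bakshi–Shibata reduction, in which the (R)-oxazaborolidine treats the α-methyl vinyl arm as the large group and delivers hydride 1,2 to give the (S)-allylic alcohol.

Step 2
Reactants: 2 (1S)-2,4,4-trimethylcyclohex-2-en-1-ol
Product: 4 ethyl [(1R)-2,6,6-trimethylcyclohex-2-en-1-yl]acetate, via ketene acetal 3 (not isolated)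
Conditions: MeC(OEt)3, EtCO2H (cat.), 140 °C, EtOH distilled off
Reagents that add atoms: triethyl orthoacetate, CCOC(C)(OCC)OCC
Why: Johnson–Claisen rearrangement, a suprafacial [3,3] shift on the ring face that carried the C–O bond, so the (1S) carbinol centre is transferred to the new (1R) C–C stereocentre next to the gem-dimethyl carbon (the future C6').

Step 3
Reactants: 4 ethyl [(1R)-2,6,6-trimethylcyclohex-2-en-1-yl]acetate
Product: 5 2-[(1R)-2,6,6-trimethylcyclohex-2-en-1-yl]ethan-1-ol
Conditions: LiAlH4, Et2O, 0 °C; aqueous NaOH work-up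
Reagents that add atoms: none
Why: Hydride reduction of the ester with LiAlH4; the isolated trisubstituted alkene and the stereocentre are inert.

Step 4
Reactants: 5 2-[(1R)-2,6,6-trimethylcyclohex-2-en-1-yl]ethan-1-ol
Product: 6 (6R)-6-(2-bromoethyl)-1,5,5-trimethylcyclohex-1-ene
Conditions: CBr4, PPh3, CH2Cl2, 0 °C
Reagents that add atoms: carbon tetrabromide, BrC(Br)(Br)Br
Why: Appel reaction on an unhindered primary alcohol under neutral conditions.

Step 5
Reactants: 6 (6R)-6-(2-bromoethyl)-1,5,5-trimethylcyclohex-1-ene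
Product: 7 (4R)-4-(2-bromoethyl)-3,5,5-trimethylcyclohex-2-en-1-one
Conditions: Rh2(cap)4 (1 mol %), t-BuOOH (70 % aq., 5 equiv), K2CO3 (cat.), CH2Cl2, 25 °C
Reagents that add atoms: tert-butyl hydroperoxide, CC(C)(C)OO
Why: Rh(II)/t-BuOOH allylic oxidation by peroxyl-radical H-abstraction at the only unhindered allylic CH2 (the same position as in α-ionone → 3-oxo-α-ionone), leaving the hindered tertiary allylic C–H of the stereocentre and the alkyl bromide alone.

Step 6
Reactants: 8 3-bromofuran-2(5H)-one; 9 (2E,4E,6E)-2,7-dimethylocta-2,4,6-trienedial (3 equiv)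
Product: 12 (2E,4E,6E)-8-[(2Z)-4-bromo-5-oxofuran-2(5H)-ylidene]-2,7-dimethylocta-2,4,6-trienal, via bromosilyloxyfuran 10 (not isolated), via aldol silyl ether 11 (not isolated)
Conditions: TBSOTf (1.3 equiv), i-Pr2NEt (3 equiv), CH2Cl2, 0 °C → rt; then DBU (2 equiv), rt
Reagents that add atoms: none
Why: One-pot vinylogous Mukaiyama aldol addition of the in situ silyloxyfuran to one aldehyde of the excess dialdehyde, then DBU-induced E1cB loss of silanolate to the thermodynamically preferred Z-ylidenebutenolide; the second aldehyde is deactivated once conjugated to the lactone and unreacted 9 is recovered.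

Step 7
Reactants: 7 (4R)-4-(2-bromoethyl)-3,5,5-trimethylcyclohex-2-en-1-one; 12 (2E,4E,6E)-8-[(2Z)-4-bromo-5-oxofuran-2(5H)-ylidene]-2,7-dimethylocta-2,4,6-trienal
Product: 14 (2E,4E,6E)-2,7-dimethyl-8-[(2Z)-5-oxo-4-{2-[(1R)-2,6,6-trimethyl-4-oxocyclohex-2-en-1-yl]ethyl}furan-2(5H)-ylidene]octa-2,4,6-trienal, via alkylzinc bromide 13 (not isolated)
Conditions: Zn dust, LiCl, THF, 50 °C; then 12, Pd(OAc)2 (3 mol %), SPhos (6 mol %), THF, 25 °C
Reagents that add atoms: none
Why: Negishi sp3–sp2 cross-coupling, in which LiCl-assisted zinc insertion into the primary bromide tolerates the enone and the alkylzinc halide couples at the α-bromo-enoate C–Br bond without touching aldehyde, ketone or lactone; no stereocentre is affected.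

Step 8
Reactants: 15 (4R,6R)-4-hydroxy-2,2,6-trimethylcyclohexan-1-one (actinol); 16 (2E)-3-methylpent-2-en-4-yn-1-ol (2.5 equiv)
Product: 18 (4R,6R)-1-[(3E)-5-hydroxy-3-methylpent-3-en-1-yn-1-yl]-2,2,6-trimethylcyclohexane-1,4-diol (C1 epimers), via dilithio enynol 17 (not isolated)
Conditions: n-BuLi (5 equiv), THF, −40 °C; then 15, −40 °C → rt; H2O
Reagents that add atoms: none
Why: Acetylide 1,2-addition to the hindered ketone, with excess dianion also taking up the OH proton of 15; the new carbinol centre and the C6 methine are both destroyed in step 10, and C4 is untouched.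

Step 9
Reactants: 18 (4R,6R)-1-[(3E)-5-hydroxy-3-methylpent-3-en-1-yn-1-yl]-2,2,6-trimethylcyclohexane-1,4-diol
Product: 19 (4R,6R)-1-[(1E,3E)-5-hydroxy-3-methylpenta-1,3-dien-1-yl]-2,2,6-trimethylcyclohexane-1,4-diol
Conditions: Red-Al (4 equiv), THF, 0 °C → rt; aq. Rochelle salt
Reagents that add atoms: none
Why: Alkoxide-directed trans-hydroalumination of the tertiary propargylic alcohol followed by protonolysis gives the E-alkene, the same reduction used on the closely related abscisic-acid enynols.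

Step 10
Reactants: 19 (4R,6R)-1-[(1E,3E)-5-hydroxy-3-methylpenta-1,3-dien-1-yl]-2,2,6-trimethylcyclohexane-1,4-diol
Product: 20 [(2E,4E)-5-[(4R)-4-hydroxy-2,6,6-trimethylcyclohex-1-en-1-yl]-3-methylpenta-2,4-dien-1-yl]triphenylphosphonium bromide
Conditions: Ph3P·HBr (1.05 equiv), MeOH, rt; crystallise
Reagents that add atoms: triphenylphosphine hydrobromide, Br.c1ccc(cc1)P(c1ccccc1)c1ccccc1
Why: Carotenoid-type Wittig-salt formation, in which HBr ionises the allylic alcohols, the ring cation loses the proton next to the methyl to form the tetrasubstituted ring alkene, and PPh3 captures the pentadienyl cation at its unhindered terminus to give the crystalline all-E salt; the carbinol centre (future C3) is not involved.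

Step 11
Reactants: 20 [(2E,4E)-5-[(4R)-4-hydroxy-2,6,6-trimethylcyclohex-1-en-1-yl]-3-methylpenta-2,4-dien-1-yl]triphenylphosphonium bromide (1.1 equiv); 14 (2E,4E,6E)-2,7-dimethyl-8-[(2Z)-5-oxo-4-{2-[(1R)-2,6,6-trimethyl-4-oxocyclohex-2-en-1-yl]ethyl}furan-2(5H)-ylidene]octa-2,4,6-trienal
Product: 23 (3R,6'R)-3-hydroxy-3'-oxo-7',8'-dihydro-β,ε-caroten-19',11'-olide (all-E polyene), via phosphonium ylide 21 (not isolated), via 11Z isomer 22 (not isolated)
Conditions: NaHMDS (1.05 equiv), THF, −78 °C; then 14, −78 → 0 °C; then toluene, 60 °C, dark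
Reagents that add atoms: none
Why: Wittig olefination, in which the semi-stabilised ylide (formed with one equivalent of non-nucleophilic base, the phosphonium C–H being far more acidic than the OH) adds only to the aldehyde, and the hindered 11Z isomer formed alongside is converted thermally to the all-E polyene; no stereocentre is touched.

Step 12
Reactants: 23 (3R,6'R)-3-hydroxy-3'-oxo-7',8'-dihydro-β,ε-caroten-19',11'-olide
Product: 24 (3S,5R,6S,6'R)-5,6-epoxy-3-hydroxy-3'-oxo-5,6,7',8'-tetrahydro-β,ε-caroten-19',11'-olide (target)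
Conditions: Boc-Asp-Pro-Aib-Phe-OMe (10 mol %; Pro opposite in configuration to Asp and Phe; the peptide enantiomer that delivers 5R,6S), DMAP (10 mol %), DIC (1.5 equiv), 30 % aq. H2O2 (2 equiv), CH2Cl2, 0 °C, dark
Reagents that add atoms: hydrogen peroxide, OO
Why: Proposed new method: hydroxyl-anchored, catalyst-controlled anti-epoxidation of a carotenoid 3-hydroxy-β-end group, in which DIC/H2O2 turns the Asp side chain of a β-turn tetrapeptide into a transient peracid while a backbone carbonyl accepts a hydrogen bond from the only OH of 23 (C3–OH), so the electrophilic oxygen is held over the adjacent twisted, tetrasubstituted and most electron-rich C5=C6 bond (every other alkene is conjugated to the lactone or the ketone and deactivated) and is delivered in a concerted butterfly transition state to the face opposite the C3–O bond, the face being fixed by the chirality of the turn, which sets 5R and 6S in one event; the closest known reaction types are aspartyl-peptide peracid epoxidation that selects one alkene of a polyenol by hydrogen bonding to its hydroxyl, and the facially unselective peracid 5,6-epoxidation of carotenoids.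

## Compound list

1 | 2,4,4-trimethylcyclohex-2-en-1-one | CC1=CC(C)(C)CCC1=O | starting material
2 | (1S)-2,4,4-trimethylcyclohex-2-en-1-ol | CC1=CC(C)(C)CC[C@@H]1O | intermediate
3 | (6S)-6-[(1-ethoxyethenyl)oxy]-1,3,3-trimethylcyclohex-1-ene (mixed ketene acetal of 2) | CC1=CC(C)(C)CC[C@@H]1OC(=C)OCC | intermediate (not isolated)
4 | ethyl [(1R)-2,6,6-trimethylcyclohex-2-en-1-yl]acetate | CC1=CCCC(C)(C)[C@H]1CC(=O)OCC | intermediate
5 | 2-[(1R)-2,6,6-trimethylcyclohex-2-en-1-yl]ethan-1-ol | CC1=CCCC(C)(C)[C@H]1CCO | intermediate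
6 | (6R)-6-(2-bromoethyl)-1,5,5-trimethylcyclohex-1-ene | CC1=CCCC(C)(C)[C@H]1CCBr | intermediate
7 | (4R)-4-(2-bromoethyl)-3,5,5-trimethylcyclohex-2-en-1-one | CC1=CC(=O)CC(C)(C)[C@H]1CCBr | intermediate
8 | 3-bromofuran-2(5H)-one | O=C1OCC=C1Br | starting material
9 | (2E,4E,6E)-2,7-dimethylocta-2,4,6-trienedial (C10-dialdehyde) | O=C/C(C)=C/C=C/C=C(C)/C=O | starting material
10 | 3-bromo-2-[(tert-butyldimethylsilyl)oxy]furan | CC(C)(C)[Si](C)(C)Oc1occc1Br | intermediate (not isolated)
11 | (2E,4E,6E)-8-(4-bromo-5-oxo-2,5-dihydrofuran-2-yl)-8-[(tert-butyldimethylsilyl)oxy]-2,7-dimethylocta-2,4,6-trienal (diastereomer mixture) | O=C/C(C)=C/C=C/C=C(C)/C(O[Si](C)(C)C(C)(C)C)C1OC(=O)C(Br)=C1 | intermediate (not isolated)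
12 | (2E,4E,6E)-8-[(2Z)-4-bromo-5-oxofuran-2(5H)-ylidene]-2,7-dimethylocta-2,4,6-trienal | BrC1=C/C(=C/C(C)=C/C=C/C=C(C)/C=O)OC1=O | intermediate
13 | {2-[(1R)-2,6,6-trimethyl-4-oxocyclohex-2-en-1-yl]ethyl}zinc bromide | CC1=CC(=O)CC(C)(C)[C@H]1CC[Zn]Br | intermediate (not isolated)
14 | (2E,4E,6E)-2,7-dimethyl-8-[(2Z)-5-oxo-4-{2-[(1R)-2,6,6-trimethyl-4-oxocyclohex-2-en-1-yl]ethyl}furan-2(5H)-ylidene]octa-2,4,6-trienal | CC1=CC(=O)CC(C)(C)[C@H]1CCC1=C/C(=C/C(C)=C/C=C/C=C(C)/C=O)OC1=O | intermediate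
15 | (4R,6R)-4-hydroxy-2,2,6-trimethylcyclohexan-1-one (actinol) | CC1(C)C[C@H](O)C[C@@H](C)C1=O | starting material
16 | (2E)-3-methylpent-2-en-4-yn-1-ol | C#C/C(C)=C/CO | starting material
17 | dilithium salt of 16 (lithium acetylide, lithium alkoxide) | [Li]C#C/C(C)=C/CO[Li] | intermediate (not isolated)
18 | (4R,6R)-1-[(3E)-5-hydroxy-3-methylpent-3-en-1-yn-1-yl]-2,2,6-trimethylcyclohexane-1,4-diol (C1 epimers) | CC1(C)C[C@H](O)C[C@@H](C)C1(O)C#C/C(C)=C/CO | intermediate
19 | (4R,6R)-1-[(1E,3E)-5-hydroxy-3-methylpenta-1,3-dien-1-yl]-2,2,6-trimethylcyclohexane-1,4-diol (C1 epimers) | CC1(C)C[C@H](O)C[C@@H](C)C1(O)/C=C/C(C)=C/CO | intermediate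
20 | [(2E,4E)-5-[(4R)-4-hydroxy-2,6,6-trimethylcyclohex-1-en-1-yl]-3-methylpenta-2,4-dien-1-yl]triphenylphosphonium bromide | CC1=C(/C=C/C(C)=C/C[P+](c2ccccc2)(c2ccccc2)c2ccccc2)C(C)(C)C[C@H](O)C1.[Br-] | intermediate
21 | phosphonium ylide of 20 | CC1=C(/C=C/C(C)=C/C=P(c2ccccc2)(c2ccccc2)c2ccccc2)C(C)(C)C[C@H](O)C1 | intermediate (not isolated)
22 | 11Z isomer of 23 (cis at the newly formed C11=C12 bond, carotenoid numbering) | CC1=CC(=O)CC(C)(C)[C@H]1CCC1=C/C(=C/C(C)=C/C=C/C=C(C)/C=C\C=C(C)\C=C\C2=C(C)C[C@@H](O)CC2(C)C)OC1=O | intermediate (not isolated)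
23 | (5Z)-5-[(2E,4E,6E,8E,10E,12E)-13-[(4R)-4-hydroxy-2,6,6-trimethylcyclohex-1-en-1-yl]-2,7,11-trimethyltrideca-2,4,6,8,10,12-hexaen-1-ylidene]-3-{2-[(1R)-2,6,6-trimethyl-4-oxocyclohex-2-en-1-yl]ethyl}furan-2(5H)-one | CC1=CC(=O)CC(C)(C)[C@H]1CCC1=C/C(=C/C(C)=C/C=C/C=C(C)/C=C/C=C(C)/C=C/C2=C(C)C[C@@H](O)CC2(C)C)OC1=O | intermediate
24 | (5Z)-5-[(2E,4E,6E,8E,10E,12E)-13-[(1S,4S,6R)-4-hydroxy-2,2,6-trimethyl-7-oxabicyclo[4.1.0]heptan-1-yl]-2,7,11-trimethyltrideca-2,4,6,8,10,12-hexaen-1-ylidene]-3-{2-[(1R)-2,6,6-trimethyl-4-oxocyclohex-2-en-1-yl]ethyl}furan-2(5H)-one (the carbinol carbon is unchanged from 23; its descriptor switches from R to S by CIP priority only) | CC1=CC(=O)CC(C)(C)[C@H]1CCC1=C/C(=C/C(C)=C/C=C/C=C(C)/C=C/C=C(C)/C=C/[C@@]23O[C@]2(C)C[C@@H](O)CC3(C)C)OC1=O | target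

## Step count and risks

Total step count: 12. Longest linear sequence: 8 steps (1 → 24 through steps 1–5, 7, 11 and 12).

**Step 12 (proposed new epoxidation).** It can fail by giving the syn epoxide, by perhydrolysis of the enol lactone under DMAP/H2O2, or by acid-induced furanoid rearrangement of the vinyl epoxide. The Asp/Pro chirality pair matched to the anti face has to be assigned first by a test reaction on (3R)-3-hydroxy-β-ionone. The fallback uses known chemistry, sets out from 23 and returns at 24. Acetylation (Ac2O, pyridine, 0 °C) gives the 3-O-acetate F1, which removes any hydroxyl-directed syn delivery. Buffered peracid (mCPBA, NaHCO3, CH2Cl2, 0 °C), the classical substrate-controlled 5,6-epoxidation of carotenol acetates, gives the anti-epoxy acetate F2 together with the syn-epoxy acetate F3, which are separated by HPLC. Base-free lipase alcoholysis of F2 (Candida rugosa lipase, n-BuOH, MTBE, 35 °C) frees 24. This costs two extra steps and roughly half the material.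

**Step 7 (Negishi coupling on the polyenal bromide).** The α-bromo ylidenebutenolide trienal 12 may be reduced or decompose under Pd/Zn. The fallback moves the sp3–sp2 coupling onto the robust bromofuranone; it sets out from 13 (made from 7 as before) and 8 and returns at 14, making step 6 unnecessary. Under the same Pd(OAc)2/SPhos conditions 13 couples with 8 to give the 3-alkylfuranone F4. F4 is then condensed with dialdehyde 9 by the one-pot TBSOTf/i-Pr2NEt then DBU protocol, with TBSOTf limiting so that the more acidic butenolide and not the enone is silylated. This passes through the silyloxyfuran F5 (not isolated) and the aldol silyl ether F6 (not isolated) and gives 14.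

**Step 6 (mono-condensation of the dialdehyde with the bromofuranone).** It can fail through bis-condensation, poor Z/E control, or attack of DBU on the bromo-enoate. The fallback builds the lactone by C–O ring closure instead; it sets out from 9 and returns at 12. Statistical mono-alkynylation of 9 (lithiated TMSCHN2 from LDA, THF, −78 °C → rt, Colvin rearrangement, excess 9 recycled) gives the enynal F7. Tandem Sonogashira coupling and 5-exo-dig oxycyclization of F7 with (E)-2,3-dibromoacrylic acid (PdCl2(PPh3)2, CuI, Et3N, MeCN, rt) proceeds through the bromo-enynoic acid F8 (not isolated), coupling at the more reactive β-bromide and closing by anti-oxymetalation to the Z-ylidenebutenolide 12.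

## Further compounds

F1 | step 12 | 3-O-acetate of 23, (3R,6'R) | CC1=CC(=O)CC(C)(C)[C@H]1CCC1=C/C(=C/C(C)=C/C=C/C=C(C)/C=C/C=C(C)/C=C/C2=C(C)C[C@@H](OC(C)=O)CC2(C)C)OC1=O
F2 | step 12 | anti-epoxy acetate, 3-O-acetate of 24, (3S,5R,6S,6'R) | CC1=CC(=O)CC(C)(C)[C@H]1CCC1=C/C(=C/C(C)=C/C=C/C=C(C)/C=C/C=C(C)/C=C/[C@@]23O[C@]2(C)C[C@@H](OC(C)=O)CC3(C)C)OC1=O
F3 | step 12 | syn-epoxy acetate, (3S,5S,6R,6'R) | CC1=CC(=O)CC(C)(C)[C@H]1CCC1=C/C(=C/C(C)=C/C=C/C=C(C)/C=C/C=C(C)/C=C/[C@]23O[C@@]2(C)C[C@@H](OC(C)=O)CC3(C)C)OC1=O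
F4 | step 7 | 3-{2-[(1R)-2,6,6-trimethyl-4-oxocyclohex-2-en-1-yl]ethyl}furan-2(5H)-one | CC1=CC(=O)CC(C)(C)[C@H]1CCC1=CCOC1=O
F5 | step 7 | (4R)-4-[2-(2-{[tert-butyl(dimethyl)silyl]oxy}furan-3-yl)ethyl]-3,5,5-trimethylcyclohex-2-en-1-one | CC1=CC(=O)CC(C)(C)[C@H]1CCc1ccoc1O[Si](C)(C)C(C)(C)C
F6 | step 7 | (2E,4E,6E)-8-[(tert-butyldimethylsilyl)oxy]-2,7-dimethyl-8-(5-oxo-4-{2-[(1R)-2,6,6-trimethyl-4-oxocyclohex-2-en-1-yl]ethyl}-2,5-dihydrofuran-2-yl)octa-2,4,6-trienal (diastereomer mixture) | CC1=CC(=O)CC(C)(C)[C@H]1CCC1=CC(OC1=O)C(O[Si](C)(C)C(C)(C)C)/C(C)=C/C=C/C=C(C)/C=O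
F7 | step 6 | (2E,4E,6E)-2,7-dimethylnona-2,4,6-trien-8-ynal | C#C/C(C)=C/C=C/C=C(C)/C=O
F8 | step 6 | (2E,6E,8E,10E)-2-bromo-6,11-dimethyl-12-oxododeca-2,6,8,10-tetraen-4-ynoic acid | OC(=O)/C(Br)=C\C#C/C(C)=C/C=C/C=C(C)/C=O
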